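**Retrosynthetic overview**
- Aryl ether last: Mitsunobu coupling of umbelliferone with a primary 2,3-epoxy alcohol that already carries the lactone.
- Lactone and oxirane in one flask from an open-chain hydroxy acid whose carbinol oxygen is still masked as a secondary pinacol boronate: Oxone converts C–B to C–OH and the lactone closes, then the same oxidant with the Shi ketone epoxidises the Z-allylic alcohol.
- Open-chain acid: platinum-catalysed enantioselective diboration of an allyl group, then Suzuki coupling of the primary boronate with (Z)-3-iodobut-2-en-1-ol (sets the boron-bearing centre and the Z-olefin).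
- Quaternary carbinol centre: Seebach alkylation of the (S)-lactic acid/pivalaldehyde dioxolanone with allyl bromide.
- Ring order: temporary dioxolanone (opened again during the Suzuki coupling), then lactone followed by oxirane in the same operation; the coumarin is bought as umbelliferone.

Assumption: with Pt(dba)3 the (S,S)-TADDOL phosphonite gives the (S)-1,2-bis(boronate) from a 1-alkene (the sense that gives (R)-1,2-diols on oxidation); if the sense is the reverse, the (R,R)-ligand is used.

Step 1
Reactants: 1 (S)-lactic acid; 2 pivalaldehyde (2,2-dimethylpropanal)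
Product: 3 (2S,5S)-2-tert-butyl-5-methyl-1,3-dioxolan-4-one
Conditions: TsOH·H2O (cat.), H2SO4 (cat.), pentane, reflux, Dean–Stark; recrystallisation from pentane, −78 °C
Reagents that add atoms: none
Why: Acid-catalysed acetalisation with azeotropic water removal (Seebach dioxolanone formation) gives mainly the cis acetal, so the new acetal centre (2S) is set relative to the lactate centre under thermodynamic control and is brought to purity by crystallisation.

Step 2
Reactants: 3 (2S,5S)-2-tert-butyl-5-methyl-1,3-dioxolan-4-one; 4 allyl bromide (3-bromoprop-1-ene)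
Product: 6 (2S,5R)-2-tert-butyl-5-methyl-5-(prop-2-en-1-yl)-1,3-dioxolan-4-one, via lithium enolate 5 (not isolated)
Conditions: LDA (1.05 equiv), THF, −78 °C, 45 min; then 4 (1.5 equiv), −78 → −30 °C
Reagents that add atoms: none
Why: Seebach alkylation with self-regeneration of the stereocentre: allyl bromide attacks the planar enolate 5 anti to the tert-butyl group, so allyl takes the place of the former hydrogen and the quaternary centre (5R, the later R-configured carbinol carbon of the lactone) forms with high diastereoselectivity.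

Step 3
Reactants: 7 but-2-yn-1-ol
Product: 9 (2Z)-3-iodobut-2-en-1-ol, via cyclic alkenylaluminate 8 (not isolated)
Conditions: NaAlH2(OCH2CH2OCH3)2 (Red-Al, 1.4 equiv), Et2O, 0 °C → rt; then I2 (1.5 equiv), THF, −78 → 0 °C
Reagents that add atoms: iodine (I2), [I][I]
Why: Hydroxyl-directed trans-hydroalumination of the propargylic alcohol places aluminium on C3 inside a five-membered alkoxyaluminate, and iodinolysis of the C–Al bond with retention gives the vinyl iodide with iodine cis to CH2OH (Z).

Step 4
Reactants: 6 (2S,5R)-2-tert-butyl-5-methyl-5-(prop-2-en-1-yl)-1,3-dioxolan-4-one; 9 (2Z)-3-iodobut-2-en-1-ol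
Product: 12 (2R,4S,6Z)-2,8-dihydroxy-2,6-dimethyl-4-(4,4,5,5-tetramethyl-1,3,2-dioxaborolan-2-yl)oct-6-enoic acid, via bis(boronate) 10 (not isolated), via potassium carboxylate 11 (not isolated)
Conditions: B2pin2 (1.05 equiv), Pt(dba)3 (3 mol %), (S,S)-3,5-diisopropylphenyl-TADDOL phenylphosphonite (6 mol %), THF, 60 °C, 6 h; then 9 (1.2 equiv), Pd(OAc)2 (2 mol %), RuPhos (2 mol %), KOH (5 equiv), THF–H2O 10:1, 70 °C, 12 h; then aq. HCl to pH 3, 0 °C
Reagents that add atoms: bis(pinacolato)diboron, CC1(C)OB(OC1(C)C)B1OC(C)(C)C(C)(C)O1; potassium hydroxide, [K+].[OH-]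
Why: Morken diboration/cross-coupling: the chiral platinum–phosphonite catalyst adds both boryl groups to one face of the terminal alkene and so sets the boron-bearing centre (S) by catalyst control, only the primary boronate (activated by its neighbour) then undergoes Suzuki–Miyaura coupling with retention of the Z geometry of 9, and the aqueous KOH saponifies the dioxolanone and releases the auxiliary.

Step 5
Reactants: 12 (2R,4S,6Z)-2,8-dihydroxy-2,6-dimethyl-4-(4,4,5,5-tetramethyl-1,3,2-dioxaborolan-2-yl)oct-6-enoic acid
Product: 15 (3R,5R)-3-hydroxy-5-{[(2S,3R)-3-(hydroxymethyl)-2-methyloxiran-2-yl]methyl}-3-methyloxolan-2-one, via trihydroxy acid 13 (not isolated), via hydroxy lactone 14 (not isolated)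
Conditions: Oxone (2KHSO5·KHSO4·K2SO4, 0.6 equiv), MeCN–H2O 2:1, 0 °C → rt, 2 h; then K2CO3 to pH 9.5–10, D-fructose-derived Shi ketone (30 mol %), Bu4NHSO4 (5 mol %), Na2B4O7 buffer, CH2(OMe)2–MeCN, Oxone (1.4 equiv) and K2CO3 added over 2 h, 0 °C
Reagents that add atoms: potassium peroxymonosulfate (KHSO5 of Oxone), [K+].[O-]S(=O)(=O)OO
Why: Proposed new method: one terminal oxidant makes both oxygen transfers in one flask, first peroxymonosulfate adds to boron and the 1,2-shift turns the secondary C–B bond into C–OH with retention while the acidic Oxone medium closes the γ-hydroxy acid to the lactone (ring one), then after buffering the dioxirane of the Shi ketone epoxidises the Z-trisubstituted allylic alcohol through the spiro transition state with the olefinic hydrogen in the hindered quadrant, on the face that D-(−)-tartrate selects in a Sharpless epoxidation, to set both oxirane centres (ring two); the closest known reactions are the Oxone oxidation of alkyl pinacol boronates and the Shi epoxidation of allylic alcohols.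

Step 6
Reactants: 15 (3R,5R)-3-hydroxy-5-{[(2S,3R)-3-(hydroxymethyl)-2-methyloxiran-2-yl]methyl}-3-methyloxolan-2-one; 16 umbelliferone (7-hydroxy-2H-chromen-2-one)
Product: 17 7-{[(2R,3S)-3-{[(2R,4R)-4-hydroxy-4-methyl-5-oxooxolan-2-yl]methyl}-3-methyloxiran-2-yl]methoxy}-2H-chromen-2-one
Conditions: PPh3 (1.3 equiv), DIAD (1.3 equiv), THF, 0 °C → rt
Reagents that add atoms: none
Why: Mitsunobu etherification: the acidic phenol (pKa about 7.8) displaces the oxyphosphonium of the primary alcohol at CH2, so no stereocentre is touched and the tertiary alcohol, the lactone and the oxirane stay intact.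

**Compound list**
1 | (S)-lactic acid | C[C@H](O)C(=O)O | starting material
2 | pivalaldehyde (2,2-dimethylpropanal) | CC(C)(C)C=O | starting material
3 | (2S,5S)-2-tert-butyl-5-methyl-1,3-dioxolan-4-one | C[C@@H]1O[C@H](C(C)(C)C)OC1=O | intermediate
4 | allyl bromide (3-bromoprop-1-ene) | C=CCBr | starting material
5 | lithium (2S)-2-tert-butyl-5-methyl-1,3-dioxol-4-olate (lithium enolate of 3) | CC1=C(O[Li])O[C@@H](C(C)(C)C)O1 | intermediate
6 | (2S,5R)-2-tert-butyl-5-methyl-5-(prop-2-en-1-yl)-1,3-dioxolan-4-one | C=CC[C@@]1(C)O[C@H](C(C)(C)C)OC1=O | intermediate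
7 | but-2-yn-1-ol | CC#CCO | starting material
8 | sodium 2,2-bis(2-methoxyethoxy)-3-methyl-2,5-dihydro-1,2-oxaluminol-2-uide (cyclic alkenylaluminate) | [Na+].CC1=CCO[Al-]1(OCCOC)OCCOC | intermediate
9 | (2Z)-3-iodobut-2-en-1-ol | C/C(I)=C/CO | intermediate
10 | (2S,5R)-5-[(2S)-2,3-bis(4,4,5,5-tetramethyl-1,3,2-dioxaborolan-2-yl)propyl]-2-tert-butyl-5-methyl-1,3-dioxolan-4-one | CC1(C)OB(OC1(C)C)C[C@H](B2OC(C)(C)C(C)(C)O2)C[C@@]3(C)O[C@H](C(C)(C)C)OC3=O | intermediate
11 | potassium (2R,4S)-2-hydroxy-2-methyl-4,5-bis(4,4,5,5-tetramethyl-1,3,2-dioxaborolan-2-yl)pentanoate | [K+].C[C@@](O)(C[C@H](CB1OC(C)(C)C(C)(C)O1)B2OC(C)(C)C(C)(C)O2)C(=O)[O-] | intermediate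
12 | (2R,4S,6Z)-2,8-dihydroxy-2,6-dimethyl-4-(4,4,5,5-tetramethyl-1,3,2-dioxaborolan-2-yl)oct-6-enoic acid | C[C@@](O)(C[C@@H](B1OC(C)(C)C(C)(C)O1)C/C(C)=C\CO)C(=O)O | intermediate
13 | (2R,4S,6Z)-2,4,8-trihydroxy-2,6-dimethyloct-6-enoic acid | C[C@@](O)(C[C@@H](O)C/C(C)=C\CO)C(=O)O | intermediate
14 | (3R,5S)-3-hydroxy-5-[(2Z)-4-hydroxy-2-methylbut-2-en-1-yl]-3-methyloxolan-2-one | C[C@@]1(O)C[C@H](C/C(C)=C\CO)OC1=O | intermediate
15 | (3R,5R)-3-hydroxy-5-{[(2S,3R)-3-(hydroxymethyl)-2-methyloxiran-2-yl]methyl}-3-methyloxolan-2-one | C[C@@]1(O)C[C@H](C[C@]2(C)O[C@@H]2CO)OC1=O | intermediate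
16 | umbelliferone (7-hydroxy-2H-chromen-2-one) | O=c1ccc2ccc(O)cc2o1 | starting material
17 | 7-{[(2R,3S)-3-{[(2R,4R)-4-hydroxy-4-methyl-5-oxooxolan-2-yl]methyl}-3-methyloxiran-2-yl]methoxy}-2H-chromen-2-one | C[C@@]1(O)C[C@H](C[C@]2(C)O[C@@H]2COc2ccc3ccc(=O)oc3c2)OC1=O | target

**Step count and risks**

Total: 6 steps. Longest linear sequence: 5 steps (steps 1, 2, 4, 5, 6); step 3 is the side branch.

The three steps most likely to fail:

Step 4. The risks are the facial sense and level of the diboration next to a quaternary centre, and a Suzuki coupling that has to run while the dioxolanone is being saponified. The fallback sets out from 3 and comes back to the route at 14, taking the carbinol centre from the chiral pool. The enolate 5 is alkylated with (S)-oxiran-2-ylmethyl trifluoromethanesulfonate F1 (made from commercial (R)-glycidol with Tf2O and 2,6-lutidine in CH2Cl2 at −78 °C). Direct displacement of triflate gives the epoxide (2S,5R)-2-tert-butyl-5-methyl-5-[(2R)-oxiran-2-ylmethyl]-1,3-dioxolan-4-one F2. Nickel-catalysed reductive coupling of F2 with 9 (NiCl2(glyme), 2,2'-bipyridine, NaI, Et3N·HCl, zinc dust, DMPU, rt) opens the epoxide with iodide at the terminal carbon and joins that carbon to the alkenyl iodide. The product is the homoallylic alcohol (2S,5R)-2-tert-butyl-5-[(2S,4Z)-2,6-dihydroxy-4-methylhex-4-en-1-yl]-5-methyl-1,3-dioxolan-4-one F3, which closes onto the dioxolanone carbonyl with a trace of TsOH in CH2Cl2 and gives isolated 14. Compound 14 is then epoxidised under the buffered second stage of step 5 alone to reach 15.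

Step 5. The risks are acid-promoted ionisation of the allylic alcohol during the first stage, partial hydrolysis of the α-hydroxy lactone at pH 9.5–10, and a lower enantioface selectivity of the Shi ketone for a Z-trisubstituted olefin than for the E series. The fallback sets out from 12 and comes back at 15; it separates the two oxidations and changes the source of asymmetric induction. Oxidation with NaBO3·4H2O in THF–H2O and acidification to pH 2 give isolated 14. Sharpless asymmetric epoxidation (Ti(OiPr)4, D-(−)-diethyl tartrate, t-BuOOH, 4 Å sieves, CH2Cl2, −20 °C) then gives 15 under titanium–tartrate control, the established method for nerol-type Z-allylic alcohols. No new compound arises on this path (F0).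

Step 6. The risks are the polarity of 15 and possible opening or Payne-type migration of the epoxy alcohol under Mitsunobu conditions. The fallback sets out from 15 and comes back at 17. The primary hydroxyl is sulfonylated selectively (3-nitrobenzenesulfonyl chloride, Et3N, CH2Cl2, −20 °C) to give [(2R,3S)-3-{[(2R,4R)-4-hydroxy-4-methyl-5-oxooxolan-2-yl]methyl}-3-methyloxiran-2-yl]methyl 3-nitrobenzenesulfonate F4. Umbelliferone 16 with Cs2CO3 in DMF at rt then displaces the sulfonate directly at the primary carbon and gives 17.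

Further compounds
F1 | step 4 | (S)-oxiran-2-ylmethyl trifluoromethanesulfonate | FC(F)(F)S(=O)(=O)OC[C@@H]1CO1
F2 | step 4 | (2S,5R)-2-tert-butyl-5-methyl-5-[(2R)-oxiran-2-ylmethyl]-1,3-dioxolan-4-one | C1O[C@@H]1C[C@@]2(C)O[C@H](C(C)(C)C)OC2=O
F3 | step 4 | (2S,5R)-2-tert-butyl-5-[(2S,4Z)-2,6-dihydroxy-4-methylhex-4-en-1-yl]-5-methyl-1,3-dioxolan-4-one | OC/C=C(/C)C[C@H](O)C[C@@]1(C)O[C@H](C(C)(C)C)OC1=O
F0 | step 5 | none | none
F4 | step 6 | [(2R,3S)-3-{[(2R,4R)-4-hydroxy-4-methyl-5-oxooxolan-2-yl]methyl}-3-methyloxiran-2-yl]methyl 3-nitrobenzenesulfonate | C[C@@]1(O)C[C@H](C[C@]2(C)O[C@@H]2COS(=O)(=O)c2cccc(c2)[N+](=O)[O-])OC1=O
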